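Start with the easy step: L.Q forms from L and Q on Z, so Q is the charge to settle for the next run.

    L + Q + Z → L.Q + Z, rate k1*[L]*[Q]*[Z]/(1 + ([L]/sat1)) (sat1 = 41.7 mM, k1 = 1340 M⁻² s⁻¹)
    Z + D ⇌ Z.D (K2 = 6400 M⁻¹, k2 = 6.04 M⁻¹ s⁻¹)

- oak: L 0.018 M; Q 0.0140 M (fed, over 30 min); Z 90 µM; D 0.19 mM; time 30 min; the fed solution adds 0.20 times the starting volume
- birch: L 0.018 M; Q 0.0290 M (fed, over 30 min); Z 90 µM; D 0.19 mM; time 30 min; the fed solution adds 0.20 times the starting volume

- charges are per starting volume, the dose included; the dosed solution carries all of it
- run time (oak): 30 min

1. which of these there is most of at the end, counted by the L in it, oak (L.Q / L)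
2. which of these there is most of at the end, counted by the L in it, birch (L.Q / L)
3. how much there is at the end of the one of these that leads, in percent of the L charged: oak
4. how much there is at the end of the one of these that leads, in percent of the L charged: birch

Your decision is between oak's Q charge and birch's, so work in logarithms. Call Θ the natural logarithm of the L charged over the L left. Dividing the rate of step 1 by [L] shows that Θ grows at k1[Q][Z]/(1 + [L]/sat1), and this still holds [L] in its denominator.

Here is my own reckoning. Counting D at its charge, K2[D] is 1.2, which leaves 45.1% of Z free. Now hold [L] at its charge in the denominator, an approximation that makes the decay of L pseudo-first-order at given [Q] and [Z], and dilute once by the final volume. That gives κ = 0.0317 M⁻¹ s⁻¹, the growth of Θ per unit of Q concentration. A steady feed, neglecting the Q consumed, gives a time integral of Q equal to 0.5 times the charge times the dosing time, so Θ is κ times that integral.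

That is 0.399 for oak and 0.827 for birch. L and L.Q are equal at Θ = ln(2), or 0.693. Oak stays below this and birch passes it. I therefore expect L to lead oak at 67.1% and L.Q to lead birch at 56.3%. If you want L.Q ahead at 30 min, charge birch's Q.

The forecast gives L at 69% (65% to 73%) for oak, higher than my figure. For birch it gives L.Q at 56% (51% to 61%), saying “the doubled Q dose just tips L.Q into the lead”.

The simulation gives L at 69.4% in oak and L.Q at 55.8% in birch.

Read back, Θ is 0.365 in oak and 0.817 in birch, a ratio of 2.24 against 2.07 in the charges. The gap between the flasks comes mainly from the Q charged, worth 25 percentage points of L. The forecast for oak would fail at 0.0172 M of Q, where L moves 6 points, past its 65%. Now leave oak until 50 min. Holding the 60.7% of Q free at the feed's end, κ adds 0.323 to Θ, which predicts L at 50.3%, and that flask stands at 51.1%.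

(The numbers of this flask were set for the occasion; the rest is arithmetic.)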